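The furanone ring is cut at O1–C5 and at C2–C3: the ring oxygen, the lactone carbonyl carbon and its exocyclic oxygen are then one molecule of CO2, and what remains is an ethyl ketone (C3–C4) carrying a vinyl iodide at C5 whose geometry already is that of the (E)-ylidene. In the key step the kinetic enolate is carboxylated at C3 and the new carboxylate is closed onto C5 by copper-catalysed O-vinylation with retention, so the tetronic acid core and its exocyclic C5=C6 geometry arise in one operation. The iodo enone comes from an ynone by syn-hydrostannation; (S)-citronellal supplies C7 and the (E)-trisubstituted alkene; sulfation finishes.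

Key step: step 12

Remark: the exocyclic C5=C6 bond is taken as drawn, (E), with the side chain syn to C4–O, and C7 as (S); anti-addition of a carboxylate across an alkyne would give the (Z)-isomer, so the alkene geometry is fixed before ring closure.

Numbering used: furanone O1, C2 (C=O), C3 (C–CH3), C4 (C–O), C5; side chain C6 (=CH), C7 (CH–CH3).

Step 1
Reactants: 1 3-bromofuran; 2 4-bromofuran-2-carbaldehyde
Product: 4 (4-bromofuran-2-yl)(furan-3-yl)methanol (racemic), via furan-3-yllithium 3 (not isolated)
Conditions: n-BuLi (1.0 equiv), THF, −78 °C, 20 min; then 2, −78 °C; aq. NH4Cl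
Reagents that add atoms: none
Why: Bromine–lithium exchange at −78 °C should give furan-3-yllithium without migration to the α-position, and its 1,2-addition to the aldehyde is far faster than exchange with the ring bromide of 2; the carbinol stereocentre forms as a racemate and is removed in step 2.

Step 2
Reactants: 4 (4-bromofuran-2-yl)(furan-3-yl)methanol
Product: 5 4-bromo-2-(furan-3-ylmethyl)furan
Conditions: Et3SiH (3 equiv), CF3CO2H (2 equiv), CH2Cl2, −20 → 0 °C
Reagents that add atoms: none
Why: Ionic hydrogenation: the acid ionises the carbinol to a cation stabilised by both furan rings and Et3SiH delivers hydride to it, while low temperature and excess silane should hold back Friedel–Crafts oligomerisation of the furans.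

Step 3
Reactants: 5 4-bromo-2-(furan-3-ylmethyl)furan
Product: 7 2-[5-(furan-3-ylmethyl)furan-3-yl]ethan-1-ol, via 5-(furan-3-ylmethyl)furan-3-yllithium 6 (not isolated)
Conditions: n-BuLi (1.05 equiv), THF, −78 °C; oxirane (3 equiv), BF3·OEt2 (1.1 equiv), −78 °C; aq. NH4Cl
Reagents that add atoms: oxirane, C1CO1
Why: Bromine–lithium exchange at the furan β-position followed by BF3-assisted opening of oxirane at −78 °C, where the β-lithiofuran should neither isomerise to the α-lithio species nor deprotonate the diheteroarylmethane CH2 at a competitive rate.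

Step 4
Reactants: 7 2-[5-(furan-3-ylmethyl)furan-3-yl]ethan-1-ol
Product: 8 4-(2-bromoethyl)-2-(furan-3-ylmethyl)furan
Conditions: CBr4, PPh3, CH2Cl2, 0 °C
Reagents that add atoms: carbon tetrabromide, BrC(Br)(Br)Br
Why: Appel bromination of a primary alcohol under neutral conditions that the acid-sensitive furans should tolerate.

Step 5
Reactants: 9 (S)-citronellal [(3S)-3,7-dimethyloct-6-enal]
Product: 11 (3S)-3,7-dimethyloct-6-en-1-yne, via enol nonaflate 10 (not isolated)
Conditions: C4F9SO2F (1.2 equiv), t-BuN=P(NC4H8)3 (2.3 equiv), DMF, −30 °C → rt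
Reagents that add atoms: none
Why: One-pot conversion of an enolisable aldehyde into a terminal alkyne: O-sulfonylation of the enolate gives enol nonaflate 10, which undergoes E2 elimination with the second equivalent of phosphazene base, and the product is held as its acetylide, which should protect the propargylic stereocentre against allene formation.

Step 6
Reactants: 11 (3S)-3,7-dimethyloct-6-en-1-yne
Product: 12 (2E,6S)-2,6-dimethyloct-2-en-7-yn-1-ol
Conditions: SeO2 (0.2 equiv), t-BuOOH (3 equiv), salicylic acid (0.1 equiv), CH2Cl2, 0 °C → rt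
Reagents that add atoms: tert-butyl hydroperoxide, CC(C)(C)OO
Why: Selenium dioxide allylic oxidation (ene reaction, then [2,3]-sigmatropic shift) attacks the (E)-methyl group of the trisubstituted alkene selectively and so should give the (E)-allylic alcohol, the propargylic C–H being much less reactive under catalytic conditions.

Step 7
Reactants: 12 (2E,6S)-2,6-dimethyloct-2-en-7-yn-1-ol
Product: 13 (3S,6E)-8-bromo-3,7-dimethyloct-6-en-1-yne
Conditions: CBr4, PPh3, CH2Cl2, −20 °C
Reagents that add atoms: carbon tetrabromide, BrC(Br)(Br)Br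
Why: Appel bromination of the primary allylic alcohol by SN2 displacement at low temperature, which should proceed without allylic transposition or loss of the (E) geometry.

Step 8
Reactants: 8 4-(2-bromoethyl)-2-(furan-3-ylmethyl)furan; 13 (3S,6E)-8-bromo-3,7-dimethyloct-6-en-1-yne
Product: 15 4-[(4E,8S)-4,8-dimethyldec-4-en-9-yn-1-yl]-2-(furan-3-ylmethyl)furan, via alkylmagnesium bromide 14 (not isolated)
Conditions: 8, Mg, THF, rt (gives 14, 1.5 equiv); then 13, Li2CuCl4 (3 mol%), THF, −40 → 0 °C; aq. NH4Cl
Reagents that add atoms: none
Why: Copper-catalysed sp3–sp3 coupling of an alkyl Grignard reagent with a primary allylic bromide (Kochi-type coupling) should occur at the CH2Br carbon with retention of the (E) alkene, and at −40 °C it should outrun deprotonation of the acetylenic C–H, for which the excess of 14 allows.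

Step 9
Reactants: 15 4-[(4E,8S)-4,8-dimethyldec-4-en-9-yn-1-yl]-2-(furan-3-ylmethyl)furan; 16 N-methoxy-N-methylpropanamide
Product: 18 (6S,10E)-13-[5-(furan-3-ylmethyl)furan-3-yl]-6,10-dimethyltridec-10-en-4-yn-3-one, via lithium acetylide 17 (not isolated)
Conditions: n-BuLi (1.05 equiv), THF, −78 °C; then 16, −78 → 0 °C; aq. NH4Cl
Reagents that add atoms: none
Why: Deprotonation of the terminal alkyne and acylation of the lithium acetylide with a Weinreb amide, whose chelated tetrahedral adduct prevents over-addition and releases the ynone only on work-up.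

Step 10
Reactants: 18 (6S,10E)-13-[5-(furan-3-ylmethyl)furan-3-yl]-6,10-dimethyltridec-10-en-4-yn-3-one
Product: 19 (4E,6S,10E)-13-[5-(furan-3-ylmethyl)furan-3-yl]-6,10-dimethyl-4-(tributylstannyl)trideca-4,10-dien-3-one
Conditions: Bu3SnH (1.1 equiv), Pd(PPh3)4 (2 mol%), THF, 0 °C
Reagents that add atoms: tributyltin hydride, CCCC[SnH](CCCC)CCCC
Why: Palladium-catalysed hydrostannation of a conjugated ynone is a syn addition that places tin on the carbon α to the carbonyl and hydrogen on the β-carbon, so the propionyl group and the C7 side chain should end up cis on the new double bond, which is the geometry the ylidene needs.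

Step 11
Reactants: 19 (4E,6S,10E)-α-stannyl enone
Product: 20 (4E,6S,10E)-13-[5-(furan-3-ylmethyl)furan-3-yl]-4-iodo-6,10-dimethyltrideca-4,10-dien-3-one
Conditions: I2 (1.05 equiv), CH2Cl2, −20 °C, dark; aq. Na2S2O3
Reagents that add atoms: iodine, II
Why: Iododestannylation is an ipso substitution that proceeds with retention at the sp2 carbon, so the (E)-vinyl iodide should be obtained with the acyl group and the side chain still cis, low temperature and exclusion of light guarding against iodine-catalysed isomerisation.

Step 12
Reactants: 20 (4E,6S,10E)-α-iodo enone; 21 carbon dioxide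
Product: 25 (5E)-5-{(2S,5E)-9-[5-(furan-3-ylmethyl)furan-3-yl]-2,6-dimethylnon-5-en-1-ylidene}-4-hydroxy-3-methylfuran-2(5H)-one, via lithium enolate 22 (not isolated), via lithium β-keto carboxylate 23 (not isolated), via dilithium enolate carboxylate 24 (not isolated)
Conditions: LiN(SiMe3)2 (1.05 equiv), THF, −78 °C; CO2 (1 atm), −78 °C, then Ar purge at −40 °C; LiN(SiMe3)2 (1.1 equiv), −78 °C; CuI (10 mol%), 1,10-phenanthroline (20 mol%), DMF, −78 °C → rt, dark; 1 M HCl, 0 °C
Reagents that add atoms: none
Why: Proposed new method: kinetic deprotonation gives the cross-conjugated lithium enolate 22, whose C3 is C-carboxylated by CO2 to the β-keto carboxylate 23 (new C2–C3 bond), and a second equivalent of base stores it as dianion 24, in which the enone is masked as a dienolate so that decarboxylation and oxa-Michael addition to C6 are shut down. Monovalent copper then couples the carboxylate oxygen with the neighbouring vinyl iodide (oxidative addition at C5–I, C–O reductive elimination), closing the O1–C5 bond and releasing the tetronate, which is protonated on work-up. The closest known reaction types are the C-carboxylation of ketone enolates with CO2, the silver-catalysed carboxylation–cyclisation of conjugated ynones with CO2 to tetronic acids and the copper-catalysed intramolecular O-vinylation of carboxylic acids with vinyl halides to enol lactones; their union in one pot on an α-iodo enone is the new element. The five-membered ring closes in a 5-exo mode at the sp2 carbon C5, the C5=C6 bond staying exocyclic. No stereocentre is formed: C(sp2)–O coupling proceeds with retention, so the (E) geometry installed in steps 10 and 11 is carried into the ylidene, and C7 is untouched. The step needs C- over O-carboxylation (lithium enolate), α′- over γ-deprotonation (kinetic base at −78 °C) and closure through oxygen only (C3 cannot reach C5 without forming a three-membered ring).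

Step 13
Reactants: 25 (5E)-tetronic acid
Product: 26 target, the C4–O hydrogen sulfate of 25 (CNP0018233.1)
Conditions: SO3·pyridine (3 equiv), pyridine, 0 °C → rt, dark; H+-form sulfonic acid resin, MeOH/H2O, 0 °C
Reagents that add atoms: sulfur trioxide–pyridine complex, [O-]S(=O)(=O)[n+]1ccccc1
Why: O-Sulfation of the acidic enol (a vinylogous carboxylic acid) of the tetronic acid by the sulfur trioxide–pyridine complex should be faster than C-sulfonation of the furans at 0 °C, and cation exchange then liberates the hydrogen sulfate without touching the (E)-ylidene.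

Compound list
1 | 3-bromofuran | Brc1ccoc1 | starting material
2 | 4-bromofuran-2-carbaldehyde | O=Cc1cc(Br)co1 | starting material
3 | furan-3-yllithium | [Li]c1ccoc1 | intermediate
4 | (4-bromofuran-2-yl)(furan-3-yl)methanol (racemic) | OC(c1cc(Br)co1)c1ccoc1 | intermediate
5 | 4-bromo-2-(furan-3-ylmethyl)furan | Brc1coc(Cc2ccoc2)c1 | intermediate
6 | 5-(furan-3-ylmethyl)furan-3-yllithium | [Li]c1coc(Cc2ccoc2)c1 | intermediate
7 | 2-[5-(furan-3-ylmethyl)furan-3-yl]ethan-1-ol | OCCc1coc(Cc2ccoc2)c1 | intermediate
8 | 4-(2-bromoethyl)-2-(furan-3-ylmethyl)furan | BrCCc1coc(Cc2ccoc2)c1 | intermediate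
9 | (S)-citronellal | O=CC[C@@H](C)CCC=C(C)C | starting material
10 | (3S)-3,7-dimethylocta-1,6-dien-1-yl nonafluorobutane-1-sulfonate (E/Z mixture) | FC(F)(F)C(F)(F)C(F)(F)C(F)(F)S(=O)(=O)OC=C[C@@H](C)CCC=C(C)C | intermediate
11 | (3S)-3,7-dimethyloct-6-en-1-yne | C#C[C@@H](C)CCC=C(C)C | intermediate
12 | (2E,6S)-2,6-dimethyloct-2-en-7-yn-1-ol | C#C[C@@H](C)CC/C=C(\C)CO | intermediate
13 | (3S,6E)-8-bromo-3,7-dimethyloct-6-en-1-yne | C#C[C@@H](C)CC/C=C(\C)CBr | intermediate
14 | {2-[5-(furan-3-ylmethyl)furan-3-yl]ethyl}magnesium bromide | Br[Mg]CCc1coc(Cc2ccoc2)c1 | intermediate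
15 | 4-[(4E,8S)-4,8-dimethyldec-4-en-9-yn-1-yl]-2-(furan-3-ylmethyl)furan | C#C[C@@H](C)CC/C=C(\C)CCCc1coc(Cc2ccoc2)c1 | intermediate
16 | N-methoxy-N-methylpropanamide | CCC(=O)N(C)OC | starting material
17 | lithium acetylide of 15 | [Li]C#C[C@@H](C)CC/C=C(\C)CCCc1coc(Cc2ccoc2)c1 | intermediate
18 | (6S,10E)-13-[5-(furan-3-ylmethyl)furan-3-yl]-6,10-dimethyltridec-10-en-4-yn-3-one | CCC(=O)C#C[C@@H](C)CC/C=C(\C)CCCc1coc(Cc2ccoc2)c1 | intermediate
19 | (4E,6S,10E)-13-[5-(furan-3-ylmethyl)furan-3-yl]-6,10-dimethyl-4-(tributylstannyl)trideca-4,10-dien-3-one | CCC(=O)/C(=C\[C@@H](C)CC/C=C(\C)CCCc1coc(Cc2ccoc2)c1)[Sn](CCCC)(CCCC)CCCC | intermediate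
20 | (4E,6S,10E)-13-[5-(furan-3-ylmethyl)furan-3-yl]-4-iodo-6,10-dimethyltrideca-4,10-dien-3-one | CCC(=O)/C(I)=C\[C@@H](C)CC/C=C(\C)CCCc1coc(Cc2ccoc2)c1 | intermediate
21 | carbon dioxide | O=C=O | starting material
22 | lithium enolate of 20 (C3=C4, geometry not defined) | CC=C(O[Li])/C(I)=C\[C@@H](C)CC/C=C(\C)CCCc1coc(Cc2ccoc2)c1 | intermediate
23 | lithium β-keto carboxylate (C3 epimers) | CC(C(=O)[O-])C(=O)/C(I)=C\[C@@H](C)CC/C=C(\C)CCCc1coc(Cc2ccoc2)c1.[Li+] | intermediate
24 | dilithium enolate carboxylate | CC(C(=O)[O-])=C([O-])/C(I)=C\[C@@H](C)CC/C=C(\C)CCCc1coc(Cc2ccoc2)c1.[Li+].[Li+] | intermediate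
25 | (5E)-5-{(2S,5E)-9-[5-(furan-3-ylmethyl)furan-3-yl]-2,6-dimethylnon-5-en-1-ylidene}-4-hydroxy-3-methylfuran-2(5H)-one | CC1=C(O)/C(=C\[C@@H](C)CC/C=C(\C)CCCc2coc(Cc3ccoc3)c2)OC1=O | intermediate
26 | (2E)-2-{(2S,5E)-9-[5-(furan-3-ylmethyl)furan-3-yl]-2,6-dimethylnon-5-en-1-ylidene}-4-methyl-5-oxo-2,5-dihydrofuran-3-yl hydrogen sulfate | CC1=C(OS(=O)(=O)O)/C(=C\[C@@H](C)CC/C=C(\C)CCCc2coc(Cc3ccoc3)c2)OC1=O | target

Total step count: 13. Longest linear sequence: 10 steps (steps 1–4, then 8–13).

Steps most likely to fail

Step 12 (labelled step). The β-keto carboxylate may lose CO2 before ring closure, or the carboxylate may add reversibly to C6 and so erode the alkene geometry, giving slow closure or (E)/(Z) mixtures. The fallback sets out from ynone 18 and uses the known silver-catalysed CO2 incorporation into conjugated ynones (AgOAc 10 mol%, 7-methyl-1,5,7-triazabicyclo[4.4.0]dec-5-ene, CO2 1 MPa, MeCN, 25 °C). This closes the same two bonds by anti-addition and should give the (5Z)-tetronic acid F1. Irradiation of F1 (300 nm, MeCN) should then equilibrate the exocyclic alkene; the (5E)-isomer is separated by preparative HPLC and the (Z)-isomer recycled. The route is rejoined at 25.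

Step 5. The strong base may cause propargyl–allenyl isomerisation, which would racemise the methyl-bearing carbon, or aldol self-condensation of the aldehyde before O-sulfonylation. The fallback sets out from 9: Tf2O and 2,6-di-tert-butyl-4-methylpyridine (CH2Cl2, 0 °C → rt) should give the isolable enol triflate F2 as an E/Z mixture. LiN(i-Pr)2 (2.2 equiv, THF, −78 °C) then eliminates triflate under kinetic low-temperature conditions and leaves the lithium acetylide, which is protonated on work-up. The route is rejoined at 11.

Step 13. C-sulfonation at the unsubstituted furan α-positions may compete, and the acid-labile enol sulfate may be cleaved or isomerised when the free acid is liberated. The fallback sets out from 25: 2,2,2-trichloroethyl chlorosulfate, Et3N and DMAP (THF, 0 °C) should give the neutral, chromatographable trichloroethyl-protected sulfate diester F3. Zn dust and HCO2NH4 (MeOH, rt) then remove the trichloroethyl group reductively under near-neutral conditions, and brief cation exchange gives the hydrogen sulfate. The route is rejoined at 26.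

Further compounds
F1 | step 12 | (5Z)-5-{(2S,5E)-9-[5-(furan-3-ylmethyl)furan-3-yl]-2,6-dimethylnon-5-en-1-ylidene}-4-hydroxy-3-methylfuran-2(5H)-one | CC1=C(O)/C(=C/[C@@H](C)CC/C=C(\C)CCCc2coc(Cc3ccoc3)c2)OC1=O
F2 | step 5 | (3S)-3,7-dimethylocta-1,6-dien-1-yl trifluoromethanesulfonate (E/Z mixture) | FC(F)(F)S(=O)(=O)OC=C[C@@H](C)CCC=C(C)C
F3 | step 13 | 2,2,2-trichloroethyl sulfate diester of 25 | CC1=C(OS(=O)(=O)OCC(Cl)(Cl)Cl)/C(=C\[C@@H](C)CC/C=C(\C)CCCc2coc(Cc3ccoc3)c2)OC1=O
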